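## Structural features

The target is a B-type procyanidin tetramer: four flavan-3-ol units, each a chroman (ring C) fused to a phloroglucinol-type ring A and carrying a catechol ring B at C2. Unit 1 is catechin (2,3-trans) and is bonded through C4 (α) to C6 of unit 2, whereas units 2, 3 and 4 are epicatechin (2,3-cis), joined from C4 (β) of unit 2 to C8 of unit 3 and from C4 (β) of unit 3 to C8 of unit 4. There are eleven stereocentres: three contiguous C2–C3–C4 triads (unit 1 2,3-trans-3,4-trans; units 2 and 3 2,3-cis-3,4-trans) and one C2–C3 pair in unit 4. C4 of units 1 to 3 is doubly benzylic between two ortho-oxygenated rings, so the interflavan C4–aryl bonds ionise under acid, while the free polyphenol is sensitive to air and base (catechol oxidation, C2 epimerisation through a ring B quinone methide). The phenols must therefore stay masked to the end, and strong acid must be kept away from the assembled oligomer. The real difficulty is unit 2: its ring A is substituted at C6, the less nucleophilic position in cationic couplings, and its ring C combines the contra-thermodynamic 2,3-cis arrangement with a 4-aryl bond to a further dimer. The key step uses the fact that in unit 2 the ring oxygen O1 (on C2), the 3-oxygen and the unit-3 aryl group sit on three adjacent carbons, and that C8a, which bears O1, is para to C6. Moving O1 from C2 to C3 turns ring C into a trans-2,3-dihydrobenzofuran with an exocyclic benzylic carbinol, whose benzo ring comes from a symmetrical phenol carrying unit 1 in the para position.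

## Logic of the disconnections

33 ⇐ 32 ⇐ 31. Only protecting-group C–O bonds are cut: seventeen benzyl ethers (32 to 33) and, before that, the acetate at O3 and the two pivalates on ring B of unit 2 (31 to 32). Esters go first and benzyl ethers last, so the oxidation-prone free oligomer 33 appears only in a neutral hydrogenolysis and never meets base. The forward demand is an ester cleavage that does not epimerise C2 of unit 2 and a hydrogenolysis that runs to completion.

31 ⇐ 29 (through 30). In ring C of unit 2 the O1–C2 bond and the C3–O(acetate) bond are cut and the ring oxygen is returned to C3, which contracts the chroman to a trans-2,3-dihydrobenzofuran with an exocyclic benzylic mesylate. The 2,3-cis-3,4-trans triad, which cationic coupling cannot deliver at a 6-linked unit, then follows from two stereospecific inversions, and the five-membered ring is open to a convergent annulation. The demand is that neighbouring-group participation outruns ionisation and that 30 is opened at the ring carbon.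

29 ⇐ 28 ⇐ 27. The S–O bond and then the carbinol C–H bond are cut, leaving an aryl ketone. This removes one stereocentre and exposes the acyl group of a stabilised ylide. The forward reduction must be threo-selective, because the carbinol centre becomes C2 of unit 2.

27 ⇐ 19 + 12 + 22 (through 23, 24, 25, 26). Three bonds around the five-membered ring are cut in one operation: the bond from the future C4 of unit 2 to C8 of unit 3, and the C2–C3 and O1–C2 bonds of the dihydrobenzofuran. The tetramer falls into the unit 3–unit 4 dimer, the unit 1/ring A half and a two-carbon ring B piece, a large gain in convergence. The demands are generation of 25 under basic conditions only, trans ring closure, and attack on the correct face of 25, the one stereochemical element with no adjacent centre to control it.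

22 ⇐ 21 ⇐ 20. A C–S bond and two ester C–O bonds are cut. The pivalates are placed at the outset because they must survive the ylide chemistry and deactivate ring B in the key step.

12 ⇐ 11 ⇐ 10 ⇐ 9. The carbonate C–O bond, the aryl–CHO bond and the Si–O bond are cut in turn. The formylation needs no regiocontrol: the two carbons ortho to the phenol oxygen of 10 are equivalent and the para carbon carries unit 1.

9 ⇐ 5 + 8. The bond from C4 of unit 1 to the carbon that becomes C6 of unit 2 is cut; in the forward sense 5 is re-ionised to 4. This uses 1 with all its stereocentres and turns the awkward 4→6 regiochemistry into para selectivity on a simple arene. The forward step must attack para to the silyloxy group and anti to the 3-benzyloxy group.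

5 ⇐ 3 ⇐ 1 (through 2 and 4) and 8 ⇐ 7 ⇐ 6. Only C–O and Si–O bonds are cut (4-ether, benzyl ethers, silyl ether), leading to the cheap starting materials 1 and 6. The only demand is that the benzylation of 1 does not disturb C2.

19 ⇐ 18 + 15, with 18 ⇐ 16 ⇐ 15 ⇐ 13 (through 17 and 14). The C4(unit 3)–C8(unit 4) bond is cut between a C8-brominated electrophile and the nucleophile 15, both from 13. The bromine stops self-condensation and later becomes the lithium of 23, so no regioselective functionalisation of a dimer is needed. The forward coupling must be 4β- and C8-selective.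

## Other disconnections considered

Alternative 1: The cut is the unit-3 C4 to unit-4 C8 bond, made intramolecularly. Two epicatechin halves are first tied O3 to O3 through an azelate diester; Me3SiOTf at high dilution then ionises the 4-(2-ethoxyethoxy) group of the upper half, and C8 of the lower half captures the cation, closing the 18-membered macrocycle A1.
- In its favour: strict 1:1 stoichiometry, no oligomerisation, and a tether that reinforces C8 attack and the 4β geometry. On stoichiometric control it is better than step 12, which needs a modest excess of 15.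
- Against it here: it addresses the best-behaved bond of the molecule. It costs two esterifications, tether cleavage and re-benzylation of both 3-hydroxyls, and needs high dilution. A1 also has no handle at C8 of unit 3, so a bromine would have to be carried through the macrocyclisation or introduced unselectively on a dimer with three nucleophilic sites.
- Comparison: structurally it covers only the terminal dimer; mechanistically it is the same cationic Friedel–Crafts reaction as step 12 with an equal stereochemical outcome; in step economy it is three to four steps longer than the route to 19.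

Alternative 2: The cut is C4–C4a of unit 2. An aryl ether between the unit-1-bearing symmetrical phenol and a glyceraldehyde-derived C2–C3–C4 chain carries an aldehyde at C4. BF3·OEt2 lets either equivalent ortho carbon attack it to close ring C, and in-flask exchange of the benzylic alcohol with 2-ethoxyethanol gives the dimeric electrophile A2.
- In its favour: it uses the same para/symmetry argument for the 4→6 link as the chosen plan (equal on this point), and C2 and C3 come from the chiral pool. The unit 2 C4–unit 3 C8 bond would then be formed by a classical cationic coupling in which the neighbouring 3-benzyloxy group dictates the 4β configuration. On control of that centre it is better than the chosen plan, where the same centre depends on the face selectivity of step 15.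
- Against it here: the O1–C2 aryl ether must be made at a secondary benzylic carbon with defined configuration. The α-benzyloxy aldehyde can epimerise under the Lewis acid. The final union is a 2+2 cationic coupling in which A2 can self-condense at its own free C8 and the dimeric nucleophile offers three sites, so it needs an excess of valuable dimer and puts a Lewis acid on acid-labile interflavan bonds.
- Comparison: structurally it solves the same unit; mechanistically it is cationic throughout, where the chosen route is anionic up to a buffered rearrangement; in step economy the chain synthesis is several steps longer than the two-step preparation of 22, so overall it is comparable or longer.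

Alternative 3: The cut is C2–C3 of unit 1. Ring C of unit 1 is first built one atom too large with an SO2 group between C2 and C3. KOH and CBr2F2 on alumina (Ramberg–Bäcklund with in-flask α-halogenation) then extrude SO2 through an episulfone and form the C2=C3 enol ether, giving the flav-2-ene A3. Hydroboration anti to the C4 aryl group would then be needed to set the 2,3-trans-3,4-trans pattern.
- In its favour: the contraction is purely base-mediated, so no acid touches the assembled tetramer. On that point it is better than the chosen plan, which warms the tetramer in buffered acetic acid. The hydroboration logic for a catechin unit is stereochemically sound and equal in reliability to taking the unit from the chiral pool as far as relative configuration goes.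
- Against it here: unit 1 is the one unit whose stereocentres come free with 1, yet both C2 and C3 are destroyed and rebuilt, with absolute configuration resting on C4 alone. The seven-membered sulfone needs many steps. The contraction is run on the complete tetramer with a halogenating carbene source while electron-rich ring A carbons of units 3 and 4 are exposed (only C8 of unit 2 is blocked in A3). The enol ether of A3 is acid-labile.
- Comparison: structurally it does not touch the real problem in unit 2; mechanistically it is a carbanion/episulfone extrusion where the chosen step is an oxygen-participation rearrangement; in step economy it is clearly worse.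

Key step: step 18

## Remarks before the steps

- Abbreviations: Bn = benzyl, Piv = pivaloyl, Boc = tert-butoxycarbonyl, TIPS = triisopropylsilyl, Ms = methanesulfonyl.
- PBC-4α-yl = 3,5,7,3',4'-penta-O-benzyl-(+)-catechin attached through C4, with the C4 substituent trans to the 3-benzyloxy group.
- DBD-8-yl = deca-O-benzyl-epicatechin-(4β→8)-epicatechin attached through C8 of its upper unit.
- A centre-by-centre comparison shows that 29 ((2S)-trans ring, (S)-carbinol, threo) and 31 (2,3-cis-3,4-trans) are related exactly by inversion at the carbinol carbon and at the furan C2, with the third centre unchanged.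
- Assumption on the chemistry: the para selectivity of step 5 and the face selectivity of step 15 are taken as the expected outcomes; both have fallbacks below.

## Route

Step 1
Reactants: 1 (+)-catechin
Product: 3 3,5,7,3',4'-penta-O-benzyl-(+)-catechin, via 5,7,3',4'-tetra-O-benzylcatechin 2 (not isolated)
Conditions: BnBr, K2CO3, DMF, 0 °C → rt; then NaH, BnBr, 0 °C → rt
Reagents that add atoms: benzyl bromide, BrCc1ccccc1
Why: Williamson etherification in two stages: K2CO3 ionises only the four phenols, which keeps C-benzylation and base-induced opening at C2 down, and NaH then alkylates the secondary 3-hydroxyl in the same flask; no stereocentre is involved.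

Step 2
Reactants: 3 3,5,7,3',4'-penta-O-benzyl-(+)-catechin
Product: 5 4β-(2-ethoxyethoxy)-3,5,7,3',4'-penta-O-benzyl-(+)-catechin, via flavan-4-yl cation 4 (not isolated)
Conditions: DDQ, 2-ethoxyethanol, CH2Cl2, rt
Reagents that add atoms: 2-ethoxyethanol, CCOCCO
Why: Oxidative benzylic etherification: DDQ abstracts hydride from the C4 methylene activated by the ring A oxygens, and the alcohol captures cation 4 mainly anti to the 2-aryl group (4β); the C4 configuration is immaterial because the ether is re-ionised in step 5.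

Step 3
Reactants: 6 phloroglucinol
Product: 7 3,5-bis(benzyloxy)phenol
Conditions: BnBr (2 equiv), K2CO3, DMF, 0 °C → rt; chromatography
Reagents that add atoms: benzyl bromide, BrCc1ccccc1
Why: Statistical Williamson etherification of the symmetrical triol; the diether is separated from mono- and triether, which is acceptable at the first step of a cheap building block.

Step 4
Reactants: 7 3,5-bis(benzyloxy)phenol
Product: 8 [3,5-bis(benzyloxy)phenoxy]triisopropylsilane
Conditions: TIPSCl, imidazole, DMF, rt
Reagents that add atoms: chlorotriisopropylsilane, CC(C)[Si](Cl)(C(C)C)C(C)C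
Why: Standard silylation of a phenol; the bulky TIPS group is chosen to shield both carbons ortho to this oxygen in step 5 and to survive the Lewis acid.

Step 5
Reactants: 5 4β-(2-ethoxyethoxy)-penta-O-benzyl-(+)-catechin; 8 [3,5-bis(benzyloxy)phenoxy]triisopropylsilane (excess)
Product: 9 4α-[2,6-bis(benzyloxy)-4-(triisopropylsilyloxy)phenyl]-penta-O-benzyl-(+)-catechin
Conditions: Me3SiOTf (cat.), CH2Cl2, −78 °C; Et3N quench
Reagents that add atoms: none
Why: Friedel–Crafts alkylation of an electron-rich arene (SN1): Me3SiOTf re-ionises the 4-ether of 5 to the flavan-4-yl cation 4 already met in step 2, and the TIPS group blocks the two carbons next to the silyloxy group, so the cation should enter para to it, between the benzyloxy groups, which fixes the later 4→6 link. Attack anti to the 3-benzyloxy group on the half-chair cation sets the 3,4-trans (4α) centre.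

Step 6
Reactants: 9 4α-[2,6-bis(benzyloxy)-4-(triisopropylsilyloxy)phenyl]-penta-O-benzyl-(+)-catechin
Product: 10 4α-[2,6-bis(benzyloxy)-4-hydroxyphenyl]-penta-O-benzyl-(+)-catechin
Conditions: Bu4NF, THF, 0 °C; aq. NH4Cl
Reagents that add atoms: none
Why: Fluoride-mediated desilylation of the aryl silyl ether; benzyl ethers and the C4–aryl bond are inert to fluoride and mild base.

Step 7
Reactants: 10 4α-[2,6-bis(benzyloxy)-4-hydroxyphenyl]-penta-O-benzyl-(+)-catechin
Product: 11 2,4-bis(benzyloxy)-6-hydroxy-3-(PBC-4α-yl)benzaldehyde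
Conditions: MgCl2, Et3N, (CH2O)n, THF, reflux
Reagents that add atoms: paraformaldehyde (formaldehyde), C=O
Why: Magnesium-mediated ortho-formylation (Casnati–Skattebøl): formaldehyde is delivered inside the magnesium phenoxide chelate, so only a carbon ortho to the hydroxyl reacts; both ortho carbons are equivalent, the para carbon is blocked, and a second formaldehyde serves as oxidant. The basic medium spares the acid-labile C4–aryl bond.

Step 8
Reactants: 11 2,4-bis(benzyloxy)-6-hydroxy-3-(PBC-4α-yl)benzaldehyde
Product: 12 3,5-bis(benzyloxy)-2-formyl-4-(PBC-4α-yl)phenyl tert-butyl carbonate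
Conditions: Boc2O, i-Pr2NEt, DMAP (cat.), THF, 0 °C → rt
Reagents that add atoms: di-tert-butyl dicarbonate, CC(C)(C)OC(=O)OC(=O)OC(C)(C)C
Why: DMAP-catalysed O-acylation of the phenol; the tert-butyl carbonate is the group that migrates and leaves in step 15.

Step 9
Reactants: 13 (−)-epicatechin
Product: 15 3,5,7,3',4'-penta-O-benzyl-(−)-epicatechin, via 5,7,3',4'-tetra-O-benzylepicatechin 14 (not isolated)
Conditions: BnBr, K2CO3, DMF, 0 °C → rt; then NaH, BnBr, 0 °C → rt
Reagents that add atoms: benzyl bromide, BrCc1ccccc1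
Why: Same two-stage Williamson etherification as step 1; the mild first stage protects the 2,3-cis C2 centre from base-induced epimerisation before the phenols are capped.

Step 10
Reactants: 15 3,5,7,3',4'-penta-O-benzyl-(−)-epicatechin
Product: 16 8-bromo-3,5,7,3',4'-penta-O-benzyl-(−)-epicatechin
Conditions: NBS (1.0 equiv), CH2Cl2, −78 → 0 °C
Reagents that add atoms: N-bromosuccinimide, O=C1CCC(=O)N1Br
Why: Electrophilic aromatic bromination; in 5,7-dioxygenated flavans C8 is the most nucleophilic ring A carbon, and one equivalent at low temperature should stop at the 8-bromide, which caps C8 and later serves as the lithiation handle.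

Step 11
Reactants: 16 8-bromo-penta-O-benzyl-(−)-epicatechin
Product: 18 8-bromo-4β-(2-ethoxyethoxy)-penta-O-benzyl-(−)-epicatechin, via bromoflavan-4-yl cation 17 (not isolated)
Conditions: DDQ, 2-ethoxyethanol, CH2Cl2, rt
Reagents that add atoms: 2-ethoxyethanol, CCOCCO
Why: Oxidative benzylic etherification: hydride abstraction at C4 and capture of cation 17 by the alcohol from the β face, away from the 2-aryl and 3-benzyloxy groups; the aryl bromide is inert to DDQ.

Step 12
Reactants: 18 8-bromo-4β-(2-ethoxyethoxy)-penta-O-benzyl-(−)-epicatechin; 15 penta-O-benzyl-(−)-epicatechin (modest excess)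
Product: 19 8-bromo-deca-O-benzyl-epicatechin-(4β→8)-epicatechin
Conditions: Me3SiOTf (cat.), CH2Cl2, −78 °C; Et3N quench
Reagents that add atoms: none
Why: Friedel–Crafts alkylation: Me3SiOTf re-ionises 18 to the cation 17 already met in step 11, which is captured by C8 of 15; the 2-aryl and 3-benzyloxy groups both lie on the α face, so β attack gives the 3,4-trans (4β) bond. The bromine removes the electrophile's own C8 as a nucleophile, so oligomerisation is suppressed.

Step 13
Reactants: 20 2-chloro-3',4'-dihydroxyacetophenone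
Product: 21 2-chloro-3',4'-bis(pivaloyloxy)acetophenone
Conditions: PivCl, i-Pr2NEt, DMAP (cat.), CH2Cl2, 0 °C
Reagents that add atoms: pivaloyl chloride, CC(C)(C)C(Cl)=O
Why: O-acylation of both phenols; the hindered amine should not be alkylated by the α-chloro ketone, and pivalates are chosen as base-resistant, electron-withdrawing groups for steps 15 to 18.

Step 14
Reactants: 21 2-chloro-3',4'-bis(pivaloyloxy)acetophenone
Product: 22 1-{2-[3,4-bis(pivaloyloxy)phenyl]-2-oxoethyl}thiolan-1-ium chloride
Conditions: tetrahydrothiophene, acetone, 40 °C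
Reagents that add atoms: tetrahydrothiophene, C1CCSC1
Why: SN2 alkylation of the sulfide by the carbonyl-activated α-chloro ketone; the sulfonium salt should precipitate from acetone.

Step 15
Reactants: 19 8-bromo-deca-O-benzyl-epicatechin-(4β→8)-epicatechin; 12 3,5-bis(benzyloxy)-2-formyl-4-(PBC-4α-yl)phenyl tert-butyl carbonate; 22 sulfonium chloride
Product: 27 (2S)-trans-2-[3,4-bis(pivaloyloxy)benzoyl]-4,6-bis(benzyloxy)-3-(DBD-8-yl)-5-(PBC-4α-yl)-2,3-dihydrobenzofuran, via aryllithium 23 (not isolated), via lithium phenoxide carbonate 24 (not isolated), via ortho-quinone methide 25 (not isolated), via sulfonium ylide 26 (not isolated)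
Conditions: n-BuLi, THF, −78 °C; then 12, −78 → −40 °C; then 26 [from 22, LiN(SiMe3)2, THF, −78 → 0 °C], −40 °C → rt
Reagents that add atoms: none
Why: Bromine–lithium exchange gives 23, which adds to the aldehyde of 12; the alkoxide takes over the Boc group, and phenoxide 24 expels tert-butyl carbonate on warming to give ortho-quinone methide 25 under base only. Conjugate addition of the keto-stabilised sulfur ylide 26 to the methide carbon and 5-exo-tet displacement of tetrahydrothiophene by the phenoxide ([4+1] annulation) close the ring; reversible addition and the epimerisable α-keto centre place aroyl and aryl trans. Which face of 25 is attacked (the future C4 of unit 2) rests on substrate bias and is treated among the uncertain steps.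

Step 16
Reactants: 27 trans-dihydrobenzofuran ketone
Product: 28 (2S)-trans-2-{(S)-[3,4-bis(pivaloyloxy)phenyl](hydroxy)methyl}-4,6-bis(benzyloxy)-3-(DBD-8-yl)-5-(PBC-4α-yl)-2,3-dihydrobenzofuran (threo)
Conditions: LiBH(s-Bu)3, THF, −78 °C; aq. NH4Cl
Reagents that add atoms: none
Why: Felkin–Anh (polar) addition: with the ring C–O bond antiperiplanar to the incoming hydride, the bulky non-chelating borohydride passes the small hydrogen and not C3, giving the threo (S)-carbinol; the aryl ether oxygen is a poor ligand, so a chelate leading to the erythro isomer should not compete. Aryl pivalates should survive one equivalent of this hindered hydride at −78 °C.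

Step 17
Reactants: 28 threo alcohol
Product: 29 methanesulfonate of 28 (same configuration)
Conditions: Ms2O, Et3N, DMAP (cat.), CH2Cl2, −20 → 0 °C; used without delay
Reagents that add atoms: methanesulfonic anhydride, CS(=O)(=O)OS(C)(=O)=O
Why: Sulfonylation of the secondary benzylic alcohol with retention; the anhydride avoids chloride, which could displace the benzylic sulfonate, and the acylated ring B makes the mesylate stable enough to handle cold.

Step 18
Reactants: 29 trans-dihydrobenzofuran mesylate
Product: 31 protected tetramer, via aryloxiranium ion 30 (not isolated)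
Conditions: Zn(OAc)2, AcOH–1,4-dioxane, 70 °C
Reagents that add atoms: zinc acetate, CC(=O)[O-].CC(=O)[O-].[Zn+2]; acetic acid, CC(=O)O
Why: Zn(OAc)2 assists departure of the mesylate while the dihydrobenzofuran oxygen, antiperiplanar to the C–OMs bond after rotation about the exocyclic bond, attacks the benzylic carbon from the rear (3-exo-tet) to give the bicyclic aryloxiranium ion 30. Acetate then opens 30 at the former furan C2 with a second inversion, cleaving the O–C bond shared by both rings, so the oxygen stays on the benzylic carbon and the five-membered ring becomes the six-membered ring C (a ring expansion by net 1,2-oxygen shift, not a direct 6-endo closure). The closest known reaction type is the Zn(OAc)2/AcOH ring expansion of 2-(1-mesyloxyalkyl)tetrahydrofurans to 3-acetoxytetrahydropyrans through bridged oxonium ions, together with oxygen-participation rearrangements between 2-(1-sulfonyloxyalkyl)-2,3-dihydrobenzofurans and 3-substituted chromans. C2 of unit 2 is set by inversion of the (S)-carbinol centre and C3 by inversion of the (2S) furan carbon, so the threo trans-dihydrobenzofuran must give the 2,3-cis-3,4-trans (epicatechin) pattern; C4 is carried over unchanged. Participation has to outrun SN1 ionisation and direct acetate substitution, which the two acyloxy groups on ring B (in place of alkoxy donors) and the buffered, weakly nucleophilic medium should secure. Opening must occur at the furan carbon and not at the benzylic one; release of the bicyclic strain into an unstrained chroman with an equatorial aryl group and the damped benzylic character of the carbon bearing the acylated ring favour this. The trans relation between the side chain and the unit-3 aryl group keeps neighbouring benzyloxy oxygens from reaching the benzylic carbon, and buffered acetic acid at 70 °C should leave benzyl ethers, pivalates and interflavan bonds intact.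

Step 19
Reactants: 31 protected tetramer (3-O-acetate, ring B dipivalate)
Product: 32 heptadeca-O-benzyl tetramer with free 3-OH, 3'-OH and 4'-OH in unit 2
Conditions: NaOMe, MeOH–THF, degassed, 0 °C → rt; AcOH quench
Reagents that add atoms: none
Why: Zemplén-type transesterification removes the secondary acetate and both aryl pivalates while benzyl ethers are inert. Exclusion of oxygen, low temperature and an acidic quench protect the liberated catechol and keep C2 of unit 2 from epimerising through a ring B quinone methide.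

Step 20
Reactants: 32 heptadeca-O-benzyl tetramer
Product: 33 target
Conditions: H2 (1 atm), Pd(OH)2 on carbon, THF–MeOH–H2O, rt; filtration under argon, lyophilisation
Reagents that add atoms: none
Why: Hydrogenolysis of seventeen benzyl ethers under neutral conditions; the interflavan bonds and the cyclic benzylic ethers of ring C are not cleaved under these conditions, and neither acid nor base touches the free oligomer.

## Compound list

1 | (+)-catechin, (2R,3S) | Oc1cc(O)c2c(c1)O[C@H](c1ccc(O)c(O)c1)[C@@H](O)C2 | starting material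
2 | 5,7,3',4'-tetra-O-benzyl-(+)-catechin (formed in the flask, not isolated) | c9ccccc9COc1cc(OCc9ccccc9)c2c(c1)O[C@H](c1ccc(OCc9ccccc9)c(OCc9ccccc9)c1)[C@@H](O)C2 | intermediate
3 | 3,5,7,3',4'-penta-O-benzyl-(+)-catechin | c9ccccc9COc1cc(OCc9ccccc9)c2c(c1)O[C@H](c1ccc(OCc9ccccc9)c(OCc9ccccc9)c1)[C@@H](OCc9ccccc9)C2 | intermediate
4 | penta-O-benzylcatechin C4 (flavan-4-yl) cation (formed in the flask, not isolated) | c9ccccc9COc1cc(OCc9ccccc9)c2c(c1)O[C@H](c1ccc(OCc9ccccc9)c(OCc9ccccc9)c1)[C@@H](OCc9ccccc9)[CH+]2 | intermediate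
5 | 4β-(2-ethoxyethoxy)-3,5,7,3',4'-penta-O-benzyl-(+)-catechin (3,4-cis) | c9ccccc9COc1cc(OCc9ccccc9)c2c(c1)O[C@H](c1ccc(OCc9ccccc9)c(OCc9ccccc9)c1)[C@@H](OCc9ccccc9)[C@H]2OCCOCC | intermediate
6 | phloroglucinol | Oc1cc(O)cc(O)c1 | starting material
7 | 3,5-bis(benzyloxy)phenol | Oc1cc(OCc9ccccc9)cc(OCc9ccccc9)c1 | intermediate
8 | [3,5-bis(benzyloxy)phenoxy]triisopropylsilane | CC(C)[Si](C(C)C)(C(C)C)Oc1cc(OCc9ccccc9)cc(OCc9ccccc9)c1 | intermediate
9 | 4α-[2,6-bis(benzyloxy)-4-(triisopropylsilyloxy)phenyl]-penta-O-benzyl-(+)-catechin (3,4-trans) | c9ccccc9COc1cc(OCc9ccccc9)c2c(c1)O[C@H](c1ccc(OCc9ccccc9)c(OCc9ccccc9)c1)[C@@H](OCc9ccccc9)[C@@H]2c1c(OCc9ccccc9)cc(O[Si](C(C)C)(C(C)C)C(C)C)cc1OCc9ccccc9 | intermediate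
10 | 4α-[2,6-bis(benzyloxy)-4-hydroxyphenyl]-penta-O-benzyl-(+)-catechin | c9ccccc9COc1cc(OCc9ccccc9)c2c(c1)O[C@H](c1ccc(OCc9ccccc9)c(OCc9ccccc9)c1)[C@@H](OCc9ccccc9)[C@@H]2c1c(OCc9ccccc9)cc(O)cc1OCc9ccccc9 | intermediate
11 | 2,4-bis(benzyloxy)-6-hydroxy-3-(PBC-4α-yl)benzaldehyde | c9ccccc9COc1cc(OCc9ccccc9)c2c(c1)O[C@H](c1ccc(OCc9ccccc9)c(OCc9ccccc9)c1)[C@@H](OCc9ccccc9)[C@@H]2c1c(OCc9ccccc9)cc(O)c(C=O)c1OCc9ccccc9 | intermediate
12 | 3,5-bis(benzyloxy)-2-formyl-4-(PBC-4α-yl)phenyl tert-butyl carbonate | c9ccccc9COc1cc(OCc9ccccc9)c2c(c1)O[C@H](c1ccc(OCc9ccccc9)c(OCc9ccccc9)c1)[C@@H](OCc9ccccc9)[C@@H]2c1c(OCc9ccccc9)cc(OC(=O)OC(C)(C)C)c(C=O)c1OCc9ccccc9 | intermediate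
13 | (−)-epicatechin, (2R,3R) | Oc1cc(O)c2c(c1)O[C@H](c1ccc(O)c(O)c1)[C@H](O)C2 | starting material
14 | 5,7,3',4'-tetra-O-benzyl-(−)-epicatechin (formed in the flask, not isolated) | c9ccccc9COc1cc(OCc9ccccc9)c2c(c1)O[C@H](c1ccc(OCc9ccccc9)c(OCc9ccccc9)c1)[C@H](O)C2 | intermediate
15 | 3,5,7,3',4'-penta-O-benzyl-(−)-epicatechin | c9ccccc9COc1cc(OCc9ccccc9)c2c(c1)O[C@H](c1ccc(OCc9ccccc9)c(OCc9ccccc9)c1)[C@H](OCc9ccccc9)C2 | intermediate
16 | 8-bromo-3,5,7,3',4'-penta-O-benzyl-(−)-epicatechin | c9ccccc9COc1cc(OCc9ccccc9)c2c(c1Br)O[C@H](c1ccc(OCc9ccccc9)c(OCc9ccccc9)c1)[C@H](OCc9ccccc9)C2 | intermediate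
17 | 8-bromo-penta-O-benzylepicatechin C4 (flavan-4-yl) cation (formed in the flask, not isolated) | c9ccccc9COc1cc(OCc9ccccc9)c2c(c1Br)O[C@H](c1ccc(OCc9ccccc9)c(OCc9ccccc9)c1)[C@H](OCc9ccccc9)[CH+]2 | intermediate
18 | 8-bromo-4β-(2-ethoxyethoxy)-penta-O-benzyl-(−)-epicatechin (3,4-trans) | c9ccccc9COc1cc(OCc9ccccc9)c2c(c1Br)O[C@H](c1ccc(OCc9ccccc9)c(OCc9ccccc9)c1)[C@H](OCc9ccccc9)[C@H]2OCCOCC | intermediate
19 | 8-bromo-deca-O-benzyl-epicatechin-(4β→8)-epicatechin (bromine on C8 of the upper unit) | Brc1c(OCc9ccccc9)cc(OCc9ccccc9)c3c1O[C@H](c1ccc(OCc9ccccc9)c(OCc9ccccc9)c1)[C@H](OCc9ccccc9)[C@H]3c1c(OCc9ccccc9)cc(OCc9ccccc9)c3c1O[C@H](c1ccc(OCc9ccccc9)c(OCc9ccccc9)c1)[C@H](OCc9ccccc9)C3 | intermediate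
20 | 2-chloro-3',4'-dihydroxyacetophenone | O=C(CCl)c1ccc(O)c(O)c1 | starting material
21 | 2-chloro-3',4'-bis(pivaloyloxy)acetophenone | O=C(CCl)c1ccc(OC(=O)C(C)(C)C)c(OC(=O)C(C)(C)C)c1 | intermediate
22 | 1-{2-[3,4-bis(pivaloyloxy)phenyl]-2-oxoethyl}thiolan-1-ium chloride | O=C(C[S+]1CCCC1)c1ccc(OC(=O)C(C)(C)C)c(OC(=O)C(C)(C)C)c1.[Cl-] | intermediate
23 | 8-lithio-deca-O-benzyl-epicatechin-(4β→8)-epicatechin (formed in the flask, not isolated) | [Li]c1c(OCc9ccccc9)cc(OCc9ccccc9)c3c1O[C@H](c1ccc(OCc9ccccc9)c(OCc9ccccc9)c1)[C@H](OCc9ccccc9)[C@H]3c1c(OCc9ccccc9)cc(OCc9ccccc9)c3c1O[C@H](c1ccc(OCc9ccccc9)c(OCc9ccccc9)c1)[C@H](OCc9ccccc9)C3 | intermediate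
24 | lithium 3,5-bis(benzyloxy)-2-[(tert-butoxycarbonyloxy)(DBD-8-yl)methyl]-4-(PBC-4α-yl)phenoxide (carbinol carbon not defined; formed in the flask, not isolated) | c9ccccc9COc1cc(OCc9ccccc9)c2c(c1)O[C@H](c1ccc(OCc9ccccc9)c(OCc9ccccc9)c1)[C@@H](OCc9ccccc9)[C@@H]2c1c(OCc9ccccc9)cc([O-])c(c1OCc9ccccc9)C(OC(=O)OC(C)(C)C)c1c(OCc9ccccc9)cc(OCc9ccccc9)c3c1O[C@H](c1ccc(OCc9ccccc9)c(OCc9ccccc9)c1)[C@H](OCc9ccccc9)[C@H]3c1c(OCc9ccccc9)cc(OCc9ccccc9)c3c1O[C@H](c1ccc(OCc9ccccc9)c(OCc9ccccc9)c1)[C@H](OCc9ccccc9)C3.[Li+] | intermediate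
25 | ortho-quinone methide: 3,5-bis(benzyloxy)-6-[(DBD-8-yl)methylidene]-4-(PBC-4α-yl)cyclohexa-2,4-dien-1-one (alkene geometry not defined; formed in the flask, not isolated) | c9ccccc9COc1cc(OCc9ccccc9)c2c(c1)O[C@H](c1ccc(OCc9ccccc9)c(OCc9ccccc9)c1)[C@@H](OCc9ccccc9)[C@@H]2C=1C(OCc9ccccc9)=CC(=O)C(C=1OCc9ccccc9)=Cc1c(OCc9ccccc9)cc(OCc9ccccc9)c3c1O[C@H](c1ccc(OCc9ccccc9)c(OCc9ccccc9)c1)[C@H](OCc9ccccc9)[C@H]3c1c(OCc9ccccc9)cc(OCc9ccccc9)c3c1O[C@H](c1ccc(OCc9ccccc9)c(OCc9ccccc9)c1)[C@H](OCc9ccccc9)C3 | intermediate
26 | sulfonium ylide: 2-[3,4-bis(pivaloyloxy)phenyl]-2-oxo-1-(thiolan-1-ium-1-yl)ethan-1-ide (formed in the flask, not isolated) | O=C([CH-][S+]1CCCC1)c1ccc(OC(=O)C(C)(C)C)c(OC(=O)C(C)(C)C)c1 | intermediate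
27 | (2S)-trans-2-[3,4-bis(pivaloyloxy)benzoyl]-4,6-bis(benzyloxy)-3-(DBD-8-yl)-5-(PBC-4α-yl)-2,3-dihydrobenzofuran (C3 is the future 4β-substituted C4 of unit 2) | c9ccccc9COc1cc(OCc9ccccc9)c2c(c1)O[C@H](c1ccc(OCc9ccccc9)c(OCc9ccccc9)c1)[C@@H](OCc9ccccc9)[C@@H]2c1c(OCc9ccccc9)cc2c(c1OCc9ccccc9)[C@H](c1c(OCc9ccccc9)cc(OCc9ccccc9)c3c1O[C@H](c1ccc(OCc9ccccc9)c(OCc9ccccc9)c1)[C@H](OCc9ccccc9)[C@H]3c1c(OCc9ccccc9)cc(OCc9ccccc9)c3c1O[C@H](c1ccc(OCc9ccccc9)c(OCc9ccccc9)c1)[C@H](OCc9ccccc9)C3)[C@@H](C(=O)c1ccc(OC(=O)C(C)(C)C)c(OC(=O)C(C)(C)C)c1)O2 | intermediate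
28 | threo alcohol: (2S)-trans-2-{(S)-[3,4-bis(pivaloyloxy)phenyl](hydroxy)methyl}-4,6-bis(benzyloxy)-3-(DBD-8-yl)-5-(PBC-4α-yl)-2,3-dihydrobenzofuran | c9ccccc9COc1cc(OCc9ccccc9)c2c(c1)O[C@H](c1ccc(OCc9ccccc9)c(OCc9ccccc9)c1)[C@@H](OCc9ccccc9)[C@@H]2c1c(OCc9ccccc9)cc2c(c1OCc9ccccc9)[C@H](c1c(OCc9ccccc9)cc(OCc9ccccc9)c3c1O[C@H](c1ccc(OCc9ccccc9)c(OCc9ccccc9)c1)[C@H](OCc9ccccc9)[C@H]3c1c(OCc9ccccc9)cc(OCc9ccccc9)c3c1O[C@H](c1ccc(OCc9ccccc9)c(OCc9ccccc9)c1)[C@H](OCc9ccccc9)C3)[C@@H]([C@@H](O)c1ccc(OC(=O)C(C)(C)C)c(OC(=O)C(C)(C)C)c1)O2 | intermediate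
29 | methanesulfonate of 28 (key-step precursor) | c9ccccc9COc1cc(OCc9ccccc9)c2c(c1)O[C@H](c1ccc(OCc9ccccc9)c(OCc9ccccc9)c1)[C@@H](OCc9ccccc9)[C@@H]2c1c(OCc9ccccc9)cc2c(c1OCc9ccccc9)[C@H](c1c(OCc9ccccc9)cc(OCc9ccccc9)c3c1O[C@H](c1ccc(OCc9ccccc9)c(OCc9ccccc9)c1)[C@H](OCc9ccccc9)[C@H]3c1c(OCc9ccccc9)cc(OCc9ccccc9)c3c1O[C@H](c1ccc(OCc9ccccc9)c(OCc9ccccc9)c1)[C@H](OCc9ccccc9)C3)[C@@H]([C@@H](OS(C)(=O)=O)c1ccc(OC(=O)C(C)(C)C)c(OC(=O)C(C)(C)C)c1)O2 | intermediate
30 | aryloxiranium ion (ring oxygen bridging furan C2 and the inverted benzylic carbon; formed in the flask, not isolated) | c9ccccc9COc1cc(OCc9ccccc9)c2c(c1)O[C@H](c1ccc(OCc9ccccc9)c(OCc9ccccc9)c1)[C@@H](OCc9ccccc9)[C@@H]2c1c(OCc9ccccc9)cc2c(c1OCc9ccccc9)[C@H](c1c(OCc9ccccc9)cc(OCc9ccccc9)c3c1O[C@H](c1ccc(OCc9ccccc9)c(OCc9ccccc9)c1)[C@H](OCc9ccccc9)[C@H]3c1c(OCc9ccccc9)cc(OCc9ccccc9)c3c1O[C@H](c1ccc(OCc9ccccc9)c(OCc9ccccc9)c1)[C@H](OCc9ccccc9)C3)[C@H]4[C@@H](c1ccc(OC(=O)C(C)(C)C)c(OC(=O)C(C)(C)C)c1)[O+]42 | intermediate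
31 | protected tetramer, unit 2 as 3-O-acetate with ring B dipivalate (2,3-cis-3,4-trans) | c9ccccc9COc1cc(OCc9ccccc9)c2c(c1)O[C@H](c1ccc(OCc9ccccc9)c(OCc9ccccc9)c1)[C@@H](OCc9ccccc9)[C@@H]2c1c(OCc9ccccc9)cc2c(c1OCc9ccccc9)[C@H](c1c(OCc9ccccc9)cc(OCc9ccccc9)c3c1O[C@H](c1ccc(OCc9ccccc9)c(OCc9ccccc9)c1)[C@H](OCc9ccccc9)[C@H]3c1c(OCc9ccccc9)cc(OCc9ccccc9)c3c1O[C@H](c1ccc(OCc9ccccc9)c(OCc9ccccc9)c1)[C@H](OCc9ccccc9)C3)[C@@H](OC(C)=O)[C@@H](c1ccc(OC(=O)C(C)(C)C)c(OC(=O)C(C)(C)C)c1)O2 | intermediate
32 | heptadeca-O-benzyl tetramer, unit 2 with free 3-OH, 3'-OH, 4'-OH | c9ccccc9COc1cc(OCc9ccccc9)c2c(c1)O[C@H](c1ccc(OCc9ccccc9)c(OCc9ccccc9)c1)[C@@H](OCc9ccccc9)[C@@H]2c1c(OCc9ccccc9)cc2c(c1OCc9ccccc9)[C@H](c1c(OCc9ccccc9)cc(OCc9ccccc9)c3c1O[C@H](c1ccc(OCc9ccccc9)c(OCc9ccccc9)c1)[C@H](OCc9ccccc9)[C@H]3c1c(OCc9ccccc9)cc(OCc9ccccc9)c3c1O[C@H](c1ccc(OCc9ccccc9)c(OCc9ccccc9)c1)[C@H](OCc9ccccc9)C3)[C@@H](O)[C@@H](c1ccc(O)c(O)c1)O2 | intermediate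
33 | CNP0228086.1 | Oc1cc(O)c2c(c1)O[C@H](c1ccc(O)c(O)c1)[C@@H](O)[C@@H]2c1c(O)cc2c(c1O)[C@H](c1c(O)cc(O)c3c1O[C@H](c1ccc(O)c(O)c1)[C@H](O)[C@H]3c1c(O)cc(O)c3c1O[C@H](c1ccc(O)c(O)c1)[C@H](O)C3)[C@@H](O)[C@@H](c1ccc(O)c(O)c1)O2 | target

## Step count and least certain steps

Total: 20 steps. Longest linear sequence: 12 steps (1 → 3 → 5 → 9 → 10 → 11 → 12 → 27 → 28 → 29 → 31 → 32 → 33; the same length from 6).

**Step 18 (key step).** Most likely to go wrong: capture of the oxiranium ion, or of the mesylate itself, at the benzylic carbon, which would return unrearranged dihydrobenzofuran acetate. Ionisation or elimination towards the 2-benzylidene enol ether may also compete. The cause is that a benzylic carbon stays intrinsically more electrophilic than the ring carbon, and an aryl ether oxygen is a weaker neighbouring group than an alkyl ether oxygen.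

Fallback, setting out from 5 and 16 and returning at 33: unit 2 would be assembled by classical cationic couplings without the rearrangement. Me3SiOTf-mediated coupling of 5 with the C8-blocked nucleophile 16, which can react only at C6, should give the deca-O-benzyl catechin-(4α→6)-8-bromoepicatechin dimer F1. DDQ and 2-ethoxyethanol would then oxidise the free C4 methylene of its lower unit, through the dimeric flavan-4-yl cation F2 (not isolated), to the 4β-(2-ethoxyethoxy) dimer F3. Bromine–lithium exchange on 19 with n-BuLi, through 23, and a methanol quench would give the bromine-free deca-O-benzyl epicatechin-(4β→8)-epicatechin F4. Me3SiOTf coupling of F3 with an excess of F4, at C8 of its upper unit, would give the 8-bromo icosa-O-benzyl tetramer F5. Hydrogenolysis over Pd(OH)2 on carbon in the presence of Et3N would then remove twenty benzyl groups and the bromine to give 33.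

**Step 15.** Most likely to go wrong: poor face selectivity in the addition of 26 to 25, because the methide carbon has no adjacent stereocentre and the chirality of unit 3 and unit 1 is remote. The two trans-dihydrobenzofurans epimeric at both new centres could then form together. Slow addition of a stabilised ylide to a donor-rich, hindered quinone methide is the second concern.

Fallback, setting out from 21 and returning at 27: face selection is handed to the reagent. Alkylation of the C2-symmetric sulfide trans-2,5-dimethylthiolane (the enantiomer that delivers 27) with 21 would give the chiral sulfonium salt trans-1-{2-[3,4-bis(pivaloyloxy)phenyl]-2-oxoethyl}-2,5-dimethylthiolan-1-ium chloride F6. Deprotonation with LiN(SiMe3)2 would give the chiral sulfonium ylide F7, which takes the place of 26 in step 15. Betaine formation is reversible, so the chiral sulfonium group can decide which diastereomeric betaine closes to 27.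

**Step 16.** Most likely to go wrong: erosion of Felkin–Anh control through partial lithium chelation between carbonyl and ring oxygen, leading towards the erythro alcohol, or partial reductive loss of a pivalate.

Fallback, setting out from 27 and returning at 28: catalyst-controlled asymmetric transfer hydrogenation (Noyori type) with RuCl[(R,R)-TsDPEN](p-cymene) and HCO2H–Et3N, using the enantiomer that reduces acetophenone to (R)-1-phenylethanol. This corresponds spatially to the (S)-carbinol here, because the alkyl group outranks the aryl group in this substrate. Stereocontrol comes from the catalyst's aryl/alkyl discrimination and not from the substrate, and the conditions are neutral to esters. No new compound arises (F0).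

**Step 5.** Most likely to go wrong: alkylation ortho to the silyloxy group competing with para attack, because that carbon is para to one benzyloxy donor and only the size of the silyl group disfavours it. A small share of the 4β epimer is the second concern.

Fallback, setting out from 5 and 6 and returning at 9: the regiochemical question is removed by a fully symmetrical nucleophile. Coupling of 5 with an excess of 6 (BF3·OEt2, THF–CH2Cl2, −40 → 0 °C) should give the 4α-(2,4,6-trihydroxyphenyl)-penta-O-benzyl-(+)-catechin F8. TIPSCl and imidazole would silylate its only unhindered phenol, the one para to the flavanyl group, to give the 4α-[2,6-dihydroxy-4-(triisopropylsilyloxy)phenyl]-penta-O-benzyl-(+)-catechin F9. BnBr and K2CO3 in acetone would then benzylate the two flanking phenols to give 9.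

## Further compounds

F1 | step 18 | deca-O-benzyl catechin-(4α→6)-8-bromoepicatechin | c9ccccc9COc1cc(OCc9ccccc9)c2c(c1)O[C@H](c1ccc(OCc9ccccc9)c(OCc9ccccc9)c1)[C@@H](OCc9ccccc9)[C@@H]2c1c(OCc9ccccc9)c(Br)c2c(c1OCc9ccccc9)C[C@@H](OCc9ccccc9)[C@@H](c1ccc(OCc9ccccc9)c(OCc9ccccc9)c1)O2
F2 | step 18 | dimeric flavan-4-yl cation: deca-O-benzyl catechin-(4α→6)-8-bromoepicatechin ionised at C4 of the lower unit (not isolated) | c9ccccc9COc1cc(OCc9ccccc9)c2c(c1)O[C@H](c1ccc(OCc9ccccc9)c(OCc9ccccc9)c1)[C@@H](OCc9ccccc9)[C@@H]2c1c(OCc9ccccc9)c(Br)c2c(c1OCc9ccccc9)[CH+][C@@H](OCc9ccccc9)[C@@H](c1ccc(OCc9ccccc9)c(OCc9ccccc9)c1)O2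
F3 | step 18 | deca-O-benzyl catechin-(4α→6)-[8-bromo-4β-(2-ethoxyethoxy)epicatechin] | c9ccccc9COc1cc(OCc9ccccc9)c2c(c1)O[C@H](c1ccc(OCc9ccccc9)c(OCc9ccccc9)c1)[C@@H](OCc9ccccc9)[C@@H]2c1c(OCc9ccccc9)c(Br)c2c(c1OCc9ccccc9)[C@H](OCCOCC)[C@@H](OCc9ccccc9)[C@@H](c1ccc(OCc9ccccc9)c(OCc9ccccc9)c1)O2
F4 | step 18 | deca-O-benzyl epicatechin-(4β→8)-epicatechin | c1c(OCc9ccccc9)cc(OCc9ccccc9)c3c1O[C@H](c1ccc(OCc9ccccc9)c(OCc9ccccc9)c1)[C@H](OCc9ccccc9)[C@H]3c1c(OCc9ccccc9)cc(OCc9ccccc9)c3c1O[C@H](c1ccc(OCc9ccccc9)c(OCc9ccccc9)c1)[C@H](OCc9ccccc9)C3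
F5 | step 18 | icosa-O-benzyl tetramer with bromine at C8 of unit 2 | c9ccccc9COc1cc(OCc9ccccc9)c2c(c1)O[C@H](c1ccc(OCc9ccccc9)c(OCc9ccccc9)c1)[C@@H](OCc9ccccc9)[C@@H]2c1c(OCc9ccccc9)c(Br)c2c(c1OCc9ccccc9)[C@H](c1c(OCc9ccccc9)cc(OCc9ccccc9)c3c1O[C@H](c1ccc(OCc9ccccc9)c(OCc9ccccc9)c1)[C@H](OCc9ccccc9)[C@H]3c1c(OCc9ccccc9)cc(OCc9ccccc9)c3c1O[C@H](c1ccc(OCc9ccccc9)c(OCc9ccccc9)c1)[C@H](OCc9ccccc9)C3)[C@@H](OCc9ccccc9)[C@@H](c1ccc(OCc9ccccc9)c(OCc9ccccc9)c1)O2
F6 | step 15 | trans-1-{2-[3,4-bis(pivaloyloxy)phenyl]-2-oxoethyl}-2,5-dimethylthiolan-1-ium chloride (one enantiomer; thiolane stereochemistry not shown here or in F7) | CC1CCC(C)[S+]1CC(=O)c1ccc(OC(=O)C(C)(C)C)c(OC(=O)C(C)(C)C)c1.[Cl-]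
F7 | step 15 | chiral sulfonium ylide: 2-[3,4-bis(pivaloyloxy)phenyl]-1-(trans-2,5-dimethylthiolan-1-ium-1-yl)-2-oxoethan-1-ide (not isolated) | CC1CCC(C)[S+]1[CH-]C(=O)c1ccc(OC(=O)C(C)(C)C)c(OC(=O)C(C)(C)C)c1
F0 | step 16 | none | none
F8 | step 5 | 4α-(2,4,6-trihydroxyphenyl)-penta-O-benzyl-(+)-catechin | c9ccccc9COc1cc(OCc9ccccc9)c2c(c1)O[C@H](c1ccc(OCc9ccccc9)c(OCc9ccccc9)c1)[C@@H](OCc9ccccc9)[C@@H]2c1c(O)cc(O)cc1O
F9 | step 5 | 4α-[2,6-dihydroxy-4-(triisopropylsilyloxy)phenyl]-penta-O-benzyl-(+)-catechin | c9ccccc9COc1cc(OCc9ccccc9)c2c(c1)O[C@H](c1ccc(OCc9ccccc9)c(OCc9ccccc9)c1)[C@@H](OCc9ccccc9)[C@@H]2c1c(O)cc(O[Si](C(C)C)(C(C)C)C(C)C)cc1O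
A1 | alternative 1 | macrocyclic 3,3''-O-azelate (18-membered ring) of 5,7,3',4'-tetra-O-benzylepicatechin-(4β→8)-5,7,3',4'-tetra-O-benzylepicatechin | c1c(OCc9ccccc9)cc(OCc9ccccc9)c3c1O[C@H](c1ccc(OCc9ccccc9)c(OCc9ccccc9)c1)[C@H](OC(=O)CCCCCCCC(=O)O[C@@H]4Cc5c(OCc9ccccc9)cc(OCc9ccccc9)c6c5O[C@@H]4c1ccc(OCc9ccccc9)c(OCc9ccccc9)c1)[C@H]36
A2 | alternative 2 | deca-O-benzyl catechin-(4α→6)-[4β-(2-ethoxyethoxy)epicatechin] | c9ccccc9COc1cc(OCc9ccccc9)c2c(c1)O[C@H](c1ccc(OCc9ccccc9)c(OCc9ccccc9)c1)[C@@H](OCc9ccccc9)[C@@H]2c1c(OCc9ccccc9)cc2c(c1OCc9ccccc9)[C@H](OCCOCC)[C@@H](OCc9ccccc9)[C@@H](c1ccc(OCc9ccccc9)c(OCc9ccccc9)c1)O2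
A3 | alternative 3 | protected tetramer with unit 1 as a 4-aryl-4H-chromene (flav-2-ene) and bromine at C8 of unit 2 | c9ccccc9COc1cc(OCc9ccccc9)c2c(c1)OC(c1ccc(OCc9ccccc9)c(OCc9ccccc9)c1)=C[C@@H]2c1c(OCc9ccccc9)c(Br)c2c(c1OCc9ccccc9)[C@H](c1c(OCc9ccccc9)cc(OCc9ccccc9)c3c1O[C@H](c1ccc(OCc9ccccc9)c(OCc9ccccc9)c1)[C@H](OCc9ccccc9)[C@H]3c1c(OCc9ccccc9)cc(OCc9ccccc9)c3c1O[C@H](c1ccc(OCc9ccccc9)c(OCc9ccccc9)c1)[C@H](OCc9ccccc9)C3)[C@@H](OCc9ccccc9)[C@@H](c1ccc(OCc9ccccc9)c(OCc9ccccc9)c1)O2
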